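The numbers stand for no real mixture; the rest is arithmetic.

I set theta beside zeta, the same flask with less Z, and reckoned a chain's length in each as one unit plus what a living end adds after that.

| setting | theta | zeta |
|---|---|---|
| Z | 5.0 mM | 1.2 mM |
| J | 0.0500 mM | 0.0500 mM |
| G | 0.21 mM | 0.21 mM |
| time | 6.0 s | 6.0 s |

    Z + Q → D + E (k1 = 1210 M⁻¹ s⁻¹)
    Z + D → E + D, rate k2*[D]*[Z] (k2 = 698 M⁻¹ s⁻¹)
    D + J → D.J (k3 = 16300 M⁻¹ s⁻¹)
    G → Q (k4 = 0.124 s⁻¹)
    Z → L (k5 = 0.00517 s⁻¹)

- the average divides the monomer in chains by the number of chains begun, living and dead together
- run time (theta): 6.0 s

1. which of the two ends with the longer chains by the average number of monomer units in a chain (chains begun, living or dead) ("neither" if they lie within 10%) (theta / zeta / neither)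
2. average number of monomer units in a chain (chains begun, living or dead) at the end, theta
3. average number of monomer units in a chain (chains begun, living or dead) at the end, zeta

**Fastest rung.** Q went first: its half-life against Z was 0.11 s in theta and 0.477 s in zeta, far shorter than the 5.6 s of G. So G → Q was the rate-limiting step, and I took the chains begun by the end as 52.5% of the G charged in both flasks.

**Middle rung.** J, charged at 23.8% of G, killed D with a half-life of 0.85 s at its charge, while the chains begun needed 2.19 s to match J. That half-life was shorter than the wait, but I saw no clean lag in those two figures, so I let the living share of the chains begun climb in a straight line from nothing to the 54.7% that J left.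

**Living time.** Half the run times that share gave 1.64 s, which I called the living time, the average time a chain begun spent growing. Z does not enter it.

**Slowest rung.** Step 5 had a half-life of 130 s, much longer than the run, and by my reckoning the chains took 12.6% of the Z, so I held Z at its charge. A living end then added 3.49 s⁻¹ units in theta and 0.838 s⁻¹ in zeta. One unit plus that pace times the living time gave 6.72 for theta and 2.37 for zeta, with theta the longer.

**The result.** The forecast named theta, with 6.7 and 2.3, holding that “chain length scales roughly with the monomer charged”. The simulation gave theta, with 6.61 and 2.17.

**Still moving.** Read back, those lengths give a living time of 1.61 s in theta and 1.40 s in zeta. Theta with twice the Z reckons to 12.4 units by my living time and simulates at 12.5. Neither flask had come to rest at 6.00 s: theta still held 82.9% of its Z and zeta 79.3%. At 60.0 s theta had 0.254% of its Z and 0.0587% of its G left, and the average length had reached 22.0 in theta and 5.44 in zeta.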